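**Plan**

1. Retrosynthesis: the acyl–oxygen bond of the malate ester is cut first. Ring B of the 1-aryl-1,2-dihydronaphthalene (C1 aryl, C2 CO2H, C3 ester carboxyl, C4 vinylic CH) is then cut at C1–C2 and C3–C4. These two bonds flank the aromatic C4a–C8a bond, so ring B is the [4+2] adduct of an ortho-quinodimethane on catechol ring A and a C2–C3 dienophile that carries both carboxyl carbons.
2. The quinodimethane is stored as a trans-2-aryl-benzocyclobutenol. This is cut at the bond between its carbinol carbon and ring A (aryl–metal addition to a diarylacetaldehyde that arises from a 1,1-diaryl oxirane), and the diaryl ketone behind it at the carbonyl–aryl bond.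
3. Forward: carbinol, ketone and oxirane are assembled and the four-membered ring is closed. Its thermal opening and cycloaddition with tert-butyl (E)-4-oxobut-2-enoate close ring B. Dehydration across C3–C4, aldehyde oxidation, esterification with di-tert-butyl L-malate and one global deprotection finish the route.
4. Stereochemistry: C1/C2 trans follows from the E,E-dienol, the E-dienophile and endo placement of the formyl group on a titanium bridge. The absolute sense comes from a titanium TADDOLate, and the malate centre from L-malic acid. C3 and C4 of the adduct are erased on purpose.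
5. Benzyl ethers and tert-butyl esters are used throughout, so that all seven protecting groups fall in one BCl3 step that spares the acyl–malate ester.

Key step: step 7

Assumption: TADDOL, trans-2,2-dimethyl-α,α,α′,α′-tetraphenyl-1,3-dioxolane-4,5-dimethanol, is taken as whichever enantiomer exposes the dienol face that leads to the (1R,2S) series; the sense has to be determined on the first run, and both enantiomers of the ligand are equally available.

**Route**

Step 1
Reactants: 1 3,4-bis(benzyloxy)benzaldehyde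
Product: 2 4,5-bis(benzyloxy)-2-bromobenzaldehyde
Conditions: Br2, NaOAc, AcOH, rt; aq. Na2S2O3
Reagents that add atoms: bromine, BrBr
Why: Electrophilic aromatic bromination should occur para to the 3-benzyloxy group and ortho to the formyl group, the only activated position that is not flanked by two substituents, while NaOAc buffers the HBr so that the benzyl ethers survive.

Step 2
Reactants: 2 4,5-bis(benzyloxy)-2-bromobenzaldehyde; 3 4-bromo-1,2-bis(benzyloxy)benzene
Product: 5 [4,5-bis(benzyloxy)-2-bromophenyl][3,4-bis(benzyloxy)phenyl]methanol (racemic), via 3,4-bis(benzyloxy)phenylmagnesium bromide 4 (not isolated)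
Conditions: 3, Mg, I2 (cat.), THF, 40 °C; then 2, THF, 0 °C → rt; aq. NH4Cl
Reagents that add atoms: none
Why: Grignard formation and 1,2-addition to the aldehyde join the two aryl units; an arylmagnesium bromide does not exchange with the aryl bromide of 2, and the racemic carbinol centre is removed in the next step.

Step 3
Reactants: 5 [4,5-bis(benzyloxy)-2-bromophenyl][3,4-bis(benzyloxy)phenyl]methanol
Product: 6 [4,5-bis(benzyloxy)-2-bromophenyl][3,4-bis(benzyloxy)phenyl]methanone
Conditions: Dess–Martin periodinane, CH2Cl2, rt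
Reagents that add atoms: none
Why: Dess–Martin oxidation of a secondary diaryl carbinol to the ketone is neutral and leaves benzyl ethers and the aryl bromide untouched.

Step 4
Reactants: 6 [4,5-bis(benzyloxy)-2-bromophenyl][3,4-bis(benzyloxy)phenyl]methanone
Product: 7 2-[4,5-bis(benzyloxy)-2-bromophenyl]-2-[3,4-bis(benzyloxy)phenyl]oxirane (racemic)
Conditions: Me3S+ I−, KOtBu, DMSO/THF, 0 °C → rt; filtration through basic alumina, used crude
Reagents that add atoms: trimethylsulfonium iodide, C[S+](C)C.[I-]
Why: Corey–Chaykovsky epoxidation: the unstabilised sulfonium methylide adds irreversibly to the diaryl ketone and the betaine closes to the terminal oxirane, which is acid-labile and is therefore not chromatographed on silica.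

Step 5
Reactants: 7 2-[4,5-bis(benzyloxy)-2-bromophenyl]-2-[3,4-bis(benzyloxy)phenyl]oxirane
Product: 10 trans-4,5-bis(benzyloxy)-2-[3,4-bis(benzyloxy)phenyl]-1,2-dihydrobenzocyclobuten-1-ol (racemic), via ortho-lithiated oxirane 8 (not isolated), via bromomagnesio diarylacetaldehyde 9 (not isolated)
Conditions: n-BuLi, THF, −78 °C; then MgBr2·OEt2, −78 °C → rt; aq. NH4Cl
Reagents that add atoms: none
Why: Bromine–lithium exchange at −78 °C outruns attack on the oxirane or the benzylic ether positions; MgBr2 then transmetalates and, as a Lewis acid, triggers a Meinwald rearrangement (1,2-hydride shift through the doubly aryl-stabilised cation) to aldehyde 9, whose aryl–magnesium bond adds to the formyl group in a 4-exo-trig closure, with the aryl group and the O–Mg group expected trans on the new ring to avoid eclipsing.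

Step 6
Reactants: 11 tert-butyl (E)-4-bromobut-2-enoate
Product: 12 tert-butyl (E)-4-oxobut-2-enoate
Conditions: N-methylmorpholine N-oxide, 4 Å MS, MeCN, 0 °C → rt
Reagents that add atoms: N-methylmorpholine N-oxide, C[N+]1([O-])CCOCC1
Why: Ganem oxidation (N-oxide variant of the Kornblum oxidation): SN2 displacement of the allylic bromide by the N-oxide oxygen and base-induced fragmentation of the alkoxyammonium salt give the aldehyde without touching the tert-butyl ester or the E alkene.

Step 7
Reactants: 10 trans-4,5-bis(benzyloxy)-2-[3,4-bis(benzyloxy)phenyl]-1,2-dihydrobenzocyclobuten-1-ol; 12 tert-butyl (E)-4-oxobut-2-enoate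
Product: 14 tert-butyl (1R,2S,3R,4R)-6,7-bis(benzyloxy)-1-[3,4-bis(benzyloxy)phenyl]-3-formyl-4-hydroxy-1,2,3,4-tetrahydronaphthalene-2-carboxylate, via titanium-bound (E,E)-dienol 13 (not isolated)
Conditions: Ti(OiPr)4, the enantiomer of TADDOL that gives (1R,2S,3R,4R)-14, 4 Å MS, toluene, rt, i-PrOH removed in vacuo; then 12, toluene, 50 °C; aq. NaHCO3
Reagents that add atoms: none
Why: Proposed new method: exchange of an isopropoxide places racemic 10 on the (TADDOLato)titanium centre as its alkoxide, relief of cyclobutene strain drives a thermal conrotatory four-electron ring opening in which the metal-bound oxygen and the aryl group both rotate outward to give the titanium-bound (E,E)-dienol 13, and the formyl oxygen of 12, bound to the same titanium, delivers the C=C bond in a concerted suprafacial [4+2] addition that rearomatises ring A. The closest known reactions are the thermal ring opening/Diels–Alder trapping of benzocyclobutenols by external dienophiles and the Ti(OiPr)4/TADDOL-controlled Diels–Alder reaction of hydroxy-ortho-quinodimethanes generated by photoenolisation, which passes through the same titanium dienolate. Ring B is closed by this endo [4+2] cycloaddition, which forms C1–C2 and C3–C4 in one event. C1 and C4 come out cis because both termini of the E,E-diene bond on one face, C3 is cis to the C4 oxygen because the titanium bridge holds the formyl group endo beside it, C2 is trans to C3 and hence trans to the C1 aryl because the E geometry of 12 is retained, and the absolute configuration (1R,2S,3R,4R) is decided by the TADDOLate aryl groups that shield one face of the dienol. The step needs regio-, endo- and facial selectivity: the bridge and the polarity match (larger diene HOMO coefficient at the aryl-bearing C1, larger dienophile LUMO coefficient at the ester-bearing carbon β to the formyl group) put the formyl group at C3, and removal of i-PrOH before heating keeps the dienolate from being protonated to a 2-benzylbenzaldehyde. Both enantiomers of 10 converge on 13, since its two stereocentres vanish on opening.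

Step 8
Reactants: 14 tert-butyl (1R,2S,3R,4R)-6,7-bis(benzyloxy)-1-[3,4-bis(benzyloxy)phenyl]-3-formyl-4-hydroxy-1,2,3,4-tetrahydronaphthalene-2-carboxylate
Product: 16 tert-butyl (1R,2S)-6,7-bis(benzyloxy)-1-[3,4-bis(benzyloxy)phenyl]-3-formyl-1,2-dihydronaphthalene-2-carboxylate, via C4 methanesulfonate 15 (not isolated)
Conditions: MsCl, Et3N, CH2Cl2, 0 °C → rt
Reagents that add atoms: none
Why: Mesylation and E1cB elimination of the β-sulfonyloxy aldehyde (C3–H is α to the formyl group and anti to the leaving group) should give the conjugated enal and erase C3 and C4, while Et3N is too weak a base to deprotonate C2, so C1 and C2 are retained.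

Step 9
Reactants: 16 tert-butyl (1R,2S)-6,7-bis(benzyloxy)-1-[3,4-bis(benzyloxy)phenyl]-3-formyl-1,2-dihydronaphthalene-2-carboxylate
Product: 17 (1R,2S)-6,7-bis(benzyloxy)-1-[3,4-bis(benzyloxy)phenyl]-2-(tert-butoxycarbonyl)-1,2-dihydronaphthalene-3-carboxylic acid
Conditions: NaClO2, NaH2PO4, 2-methyl-2-butene, t-BuOH/THF/H2O, 0 °C → rt
Reagents that add atoms: sodium chlorite, [Na+].[O-]Cl=O
Why: Pinnick oxidation converts the enal to the α,β-unsaturated acid at buffered pH without epimerising C2 or attacking the alkene, 2-methyl-2-butene removing the HOCl that would otherwise chlorinate the electron-rich rings.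

Step 10
Reactants: 18 L-malic acid
Product: 19 di-tert-butyl (S)-malate
Conditions: O-tert-butyl-N,N′-diisopropylisourea, THF/CH2Cl2, rt
Reagents that add atoms: O-tert-butyl-N,N′-diisopropylisourea, CC(C)NC(OC(C)(C)C)=NC(C)C
Why: Isourea-mediated tert-butyl esterification needs protonation of the reagent by a carboxylic acid, so both carboxyl groups are esterified while the secondary hydroxyl stays free and the stereocentre is not involved.

Step 11
Reactants: 17 (1R,2S)-6,7-bis(benzyloxy)-1-[3,4-bis(benzyloxy)phenyl]-2-(tert-butoxycarbonyl)-1,2-dihydronaphthalene-3-carboxylic acid; 19 di-tert-butyl (S)-malate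
Product: 20 di-tert-butyl (S)-2-{[(1R,2S)-6,7-bis(benzyloxy)-1-[3,4-bis(benzyloxy)phenyl]-2-(tert-butoxycarbonyl)-1,2-dihydronaphthalene-3-carbonyl]oxy}butanedioate
Conditions: DCC, DMAP (cat.), CH2Cl2, 0 °C → rt
Reagents that add atoms: none
Why: Steglich esterification through the O-acylisourea and the acylpyridinium ion acylates the hydroxyl of 19 with retention at the malate carbon; the activated acid has no hydrogen from which a ketene could form, and any core of the wrong absolute configuration would show up here as a separable diastereomer.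

Step 12
Reactants: 20 di-tert-butyl (S)-2-{[(1R,2S)-6,7-bis(benzyloxy)-1-[3,4-bis(benzyloxy)phenyl]-2-(tert-butoxycarbonyl)-1,2-dihydronaphthalene-3-carbonyl]oxy}butanedioate
Product: 21 (S)-2-{[(1R,2S)-2-carboxy-1-(3,4-dihydroxyphenyl)-6,7-dihydroxy-1,2-dihydronaphthalene-3-carbonyl]oxy}butanedioic acid (target)
Conditions: BCl3, C6HMe5, CH2Cl2, −78 → 0 °C; then H2O; reversed-phase purification under argon
Reagents that add atoms: none
Why: Lewis acid debenzylation with pentamethylbenzene as a non-basic cation scavenger cleaves the four aryl benzyl ethers, and BCl3 cleaves the three tert-butyl esters by E1 acidolysis at low temperature, conditions under which the secondary acyl–malate ester, the conjugated alkene and both ring stereocentres should be inert.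

**Compound list**

1 | 3,4-bis(benzyloxy)benzaldehyde | O=Cc1ccc(OCc2ccccc2)c(OCc2ccccc2)c1 | starting material
2 | 4,5-bis(benzyloxy)-2-bromobenzaldehyde | O=Cc1cc(OCc2ccccc2)c(OCc2ccccc2)cc1Br | intermediate
3 | 4-bromo-1,2-bis(benzyloxy)benzene | Brc1ccc(OCc2ccccc2)c(OCc2ccccc2)c1 | starting material
4 | 3,4-bis(benzyloxy)phenylmagnesium bromide | Br[Mg]c1ccc(OCc2ccccc2)c(OCc2ccccc2)c1 | intermediate
5 | [4,5-bis(benzyloxy)-2-bromophenyl][3,4-bis(benzyloxy)phenyl]methanol, racemic | OC(c1ccc(OCc2ccccc2)c(OCc2ccccc2)c1)c1cc(OCc2ccccc2)c(OCc2ccccc2)cc1Br | intermediate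
6 | [4,5-bis(benzyloxy)-2-bromophenyl][3,4-bis(benzyloxy)phenyl]methanone | O=C(c1ccc(OCc2ccccc2)c(OCc2ccccc2)c1)c1cc(OCc2ccccc2)c(OCc2ccccc2)cc1Br | intermediate
7 | 2-[4,5-bis(benzyloxy)-2-bromophenyl]-2-[3,4-bis(benzyloxy)phenyl]oxirane, racemic | Brc1cc(OCc2ccccc2)c(OCc2ccccc2)cc1C1(CO1)c1ccc(OCc2ccccc2)c(OCc2ccccc2)c1 | intermediate
8 | 2-[4,5-bis(benzyloxy)-2-lithiophenyl]-2-[3,4-bis(benzyloxy)phenyl]oxirane | [Li]c1cc(OCc2ccccc2)c(OCc2ccccc2)cc1C1(CO1)c1ccc(OCc2ccccc2)c(OCc2ccccc2)c1 | intermediate
9 | 2-[4,5-bis(benzyloxy)-2-(bromomagnesio)phenyl]-2-[3,4-bis(benzyloxy)phenyl]acetaldehyde | O=CC(c1ccc(OCc2ccccc2)c(OCc2ccccc2)c1)c1cc(OCc2ccccc2)c(OCc2ccccc2)cc1[Mg]Br | intermediate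
10 | trans-4,5-bis(benzyloxy)-2-[3,4-bis(benzyloxy)phenyl]-1,2-dihydrobenzocyclobuten-1-ol, racemic (one enantiomer drawn) | O[C@@H]1c2cc(OCc3ccccc3)c(OCc3ccccc3)cc2[C@H]1c1ccc(OCc2ccccc2)c(OCc2ccccc2)c1 | intermediate
11 | tert-butyl (E)-4-bromobut-2-enoate | BrC/C=C/C(=O)OC(C)(C)C | starting material
12 | tert-butyl (E)-4-oxobut-2-enoate | O=C/C=C/C(=O)OC(C)(C)C | intermediate
13 | (E)-{(6E)-3,4-bis(benzyloxy)-6-[3,4-bis(benzyloxy)benzylidene]cyclohexa-2,4-dien-1-ylidene}methanol, held on titanium as its TADDOLate-bound enolate (free dienol drawn) | O/C=C1\C=C(OCc2ccccc2)C(OCc2ccccc2)=C\C1=C/c1ccc(OCc2ccccc2)c(OCc2ccccc2)c1 | intermediate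
14 | tert-butyl (1R,2S,3R,4R)-6,7-bis(benzyloxy)-1-[3,4-bis(benzyloxy)phenyl]-3-formyl-4-hydroxy-1,2,3,4-tetrahydronaphthalene-2-carboxylate | O=C[C@H]1[C@@H](O)c2cc(OCc3ccccc3)c(OCc3ccccc3)cc2[C@@H](c2ccc(OCc3ccccc3)c(OCc3ccccc3)c2)[C@@H]1C(=O)OC(C)(C)C | intermediate
15 | tert-butyl (1R,2S,3R,4R)-6,7-bis(benzyloxy)-1-[3,4-bis(benzyloxy)phenyl]-3-formyl-4-(methanesulfonyloxy)-1,2,3,4-tetrahydronaphthalene-2-carboxylate | O=C[C@H]1[C@@H](OS(C)(=O)=O)c2cc(OCc3ccccc3)c(OCc3ccccc3)cc2[C@@H](c2ccc(OCc3ccccc3)c(OCc3ccccc3)c2)[C@@H]1C(=O)OC(C)(C)C | intermediate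
16 | tert-butyl (1R,2S)-6,7-bis(benzyloxy)-1-[3,4-bis(benzyloxy)phenyl]-3-formyl-1,2-dihydronaphthalene-2-carboxylate | O=CC1=Cc2cc(OCc3ccccc3)c(OCc3ccccc3)cc2[C@@H](c2ccc(OCc3ccccc3)c(OCc3ccccc3)c2)[C@@H]1C(=O)OC(C)(C)C | intermediate
17 | (1R,2S)-6,7-bis(benzyloxy)-1-[3,4-bis(benzyloxy)phenyl]-2-(tert-butoxycarbonyl)-1,2-dihydronaphthalene-3-carboxylic acid | OC(=O)C1=Cc2cc(OCc3ccccc3)c(OCc3ccccc3)cc2[C@@H](c2ccc(OCc3ccccc3)c(OCc3ccccc3)c2)[C@@H]1C(=O)OC(C)(C)C | intermediate
18 | L-malic acid, (S)-2-hydroxybutanedioic acid | O[C@@H](CC(=O)O)C(=O)O | starting material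
19 | di-tert-butyl (S)-malate | O[C@@H](CC(=O)OC(C)(C)C)C(=O)OC(C)(C)C | intermediate
20 | di-tert-butyl (S)-2-{[(1R,2S)-6,7-bis(benzyloxy)-1-[3,4-bis(benzyloxy)phenyl]-2-(tert-butoxycarbonyl)-1,2-dihydronaphthalene-3-carbonyl]oxy}butanedioate | CC(C)(C)OC(=O)C[C@H](OC(=O)C1=Cc2cc(OCc3ccccc3)c(OCc3ccccc3)cc2[C@@H](c2ccc(OCc3ccccc3)c(OCc3ccccc3)c2)[C@@H]1C(=O)OC(C)(C)C)C(=O)OC(C)(C)C | intermediate
21 | (S)-2-{[(1R,2S)-2-carboxy-1-(3,4-dihydroxyphenyl)-6,7-dihydroxy-1,2-dihydronaphthalene-3-carbonyl]oxy}butanedioic acid | O=C(O)C[C@H](OC(=O)C1=Cc2cc(O)c(O)cc2[C@@H](c2ccc(O)c(O)c2)[C@@H]1C(=O)O)C(=O)O | target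

**Count**

Total steps: 12. Longest linear sequence: 10 steps (1, 2, 3, 4, 5, 7, 8, 9, 11, 12); steps 6 and 10 are side branches.

**Steps most likely to fail**

Step 7 (proposed new method). The titanium alkoxide may open only at a temperature at which the TADDOLate no longer discriminates the two dienol faces. Residual i-PrOH may protonate the dienolate before it adds. An unbridged pathway may leak regiochemistry, or the formyl C=O may compete as the dienophile. The fallback uses known chemistry, sets out from 10 and returns at 20. Compounds 10 and 12 are heated without metal in toluene at 80–110 °C; thermal opening and hydrogen-bond-directed endo addition of the free dienol should give the racemic adduct, that is 14 together with the (1S,2R,3S,4S) adduct F1. The pair is taken through steps 8 and 9 as written, which carries along the (1S,2R,3S,4S) C4 methanesulfonate F2 (not isolated), the (1S,2R) enal F3 and the (1S,2R) acid F4. Coupling with 19 as in step 11 then gives 20 together with the (1S,2R)-core malate triester F5. These two are diastereomers and are separated by chromatography or crystallisation, after which 20 continues to step 12.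

Step 5. The aryl–metal intermediate may be quenched by the acidic α-hydrogen of the freshly formed diarylacetaldehyde (enolisation in place of 4-exo addition). Ring closure may also give a cis/trans mixture, and the cis isomer opens with a different torquoselectivity. The fallback sets out from 5 and returns at 14, bypassing the four-membered ring. Ionic hydrogenation of 5 (Et3SiH, TFA, CH2Cl2, 0 °C) should give 1-bromo-2-[3,4-bis(benzyloxy)benzyl]-4,5-bis(benzyloxy)benzene F6. Bromine–lithium exchange (n-BuLi, THF, −78 °C) and formylation with DMF give 2-[3,4-bis(benzyloxy)benzyl]-4,5-bis(benzyloxy)benzaldehyde F7. Irradiation of F7 at 366 nm with Ti(OiPr)4, TADDOL (the enantiomer that leads to the 1R,2S series) and 12 in toluene at rt (photoenolisation/Diels–Alder) generates the same dienol 13 by a light-driven 1,5-hydrogen shift and should give 14.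

Step 12. tert-Butyl cations released under BCl3 may alkylate the catechol rings as they are unmasked. Cleavage of seven groups may also stall at partly protected stages, and prolonged exposure would then erode the acyl–malate ester. The fallback sets out from 20 and returns at 21 with the two cleavage modes separated. TFA/CH2Cl2 at rt (isobutene vented) first removes only the three tert-butyl esters to give (S)-2-{[(1R,2S)-6,7-bis(benzyloxy)-1-[3,4-bis(benzyloxy)phenyl]-2-carboxy-1,2-dihydronaphthalene-3-carbonyl]oxy}butanedioic acid F8. BCl3/C6HMe5 in CH2Cl2, kept at −78 °C, then debenzylates F8 with no tert-butyl cation present.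

**Further compounds**

F1 | step 7 | tert-butyl (1S,2R,3S,4S)-6,7-bis(benzyloxy)-1-[3,4-bis(benzyloxy)phenyl]-3-formyl-4-hydroxy-1,2,3,4-tetrahydronaphthalene-2-carboxylate | O=C[C@@H]1[C@H](O)c2cc(OCc3ccccc3)c(OCc3ccccc3)cc2[C@H](c2ccc(OCc3ccccc3)c(OCc3ccccc3)c2)[C@H]1C(=O)OC(C)(C)C
F2 | step 7 | tert-butyl (1S,2R,3S,4S)-6,7-bis(benzyloxy)-1-[3,4-bis(benzyloxy)phenyl]-3-formyl-4-(methanesulfonyloxy)-1,2,3,4-tetrahydronaphthalene-2-carboxylate | O=C[C@@H]1[C@H](OS(C)(=O)=O)c2cc(OCc3ccccc3)c(OCc3ccccc3)cc2[C@H](c2ccc(OCc3ccccc3)c(OCc3ccccc3)c2)[C@H]1C(=O)OC(C)(C)C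
F3 | step 7 | tert-butyl (1S,2R)-6,7-bis(benzyloxy)-1-[3,4-bis(benzyloxy)phenyl]-3-formyl-1,2-dihydronaphthalene-2-carboxylate | O=CC1=Cc2cc(OCc3ccccc3)c(OCc3ccccc3)cc2[C@H](c2ccc(OCc3ccccc3)c(OCc3ccccc3)c2)[C@H]1C(=O)OC(C)(C)C
F4 | step 7 | (1S,2R)-6,7-bis(benzyloxy)-1-[3,4-bis(benzyloxy)phenyl]-2-(tert-butoxycarbonyl)-1,2-dihydronaphthalene-3-carboxylic acid | OC(=O)C1=Cc2cc(OCc3ccccc3)c(OCc3ccccc3)cc2[C@H](c2ccc(OCc3ccccc3)c(OCc3ccccc3)c2)[C@H]1C(=O)OC(C)(C)C
F5 | step 7 | di-tert-butyl (S)-2-{[(1S,2R)-6,7-bis(benzyloxy)-1-[3,4-bis(benzyloxy)phenyl]-2-(tert-butoxycarbonyl)-1,2-dihydronaphthalene-3-carbonyl]oxy}butanedioate | CC(C)(C)OC(=O)C[C@H](OC(=O)C1=Cc2cc(OCc3ccccc3)c(OCc3ccccc3)cc2[C@H](c2ccc(OCc3ccccc3)c(OCc3ccccc3)c2)[C@H]1C(=O)OC(C)(C)C)C(=O)OC(C)(C)C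
F6 | step 5 | 1-bromo-2-[3,4-bis(benzyloxy)benzyl]-4,5-bis(benzyloxy)benzene | Brc1cc(OCc2ccccc2)c(OCc2ccccc2)cc1Cc1ccc(OCc2ccccc2)c(OCc2ccccc2)c1
F7 | step 5 | 2-[3,4-bis(benzyloxy)benzyl]-4,5-bis(benzyloxy)benzaldehyde | O=Cc1cc(OCc2ccccc2)c(OCc2ccccc2)cc1Cc1ccc(OCc2ccccc2)c(OCc2ccccc2)c1
F8 | step 12 | (S)-2-{[(1R,2S)-6,7-bis(benzyloxy)-1-[3,4-bis(benzyloxy)phenyl]-2-carboxy-1,2-dihydronaphthalene-3-carbonyl]oxy}butanedioic acid | O=C(O)C[C@H](OC(=O)C1=Cc2cc(OCc3ccccc3)c(OCc3ccccc3)cc2[C@@H](c2ccc(OCc3ccccc3)c(OCc3ccccc3)c2)[C@@H]1C(=O)O)C(=O)O
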